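**Plan**
1. The retrosynthesis cuts the bond between the chain CH2 (called C15 here) and the methyl-bearing olefinic carbon (C14), giving primary iodide 15 and alkynol 6. The C13=C14 alkene is traced back to the triple bond of a pent-3-ynyl chain on the decalin.
2. Enabling feature: C14 carries only a methyl group besides the new bond, so the E-alkene is the syn H/C adduct of a methyl-capped alkyne. The methyl end is the less hindered alkyne carbon and takes the metal. The ring-B tertiary hydroxyl and the exocyclic methylene lie far from the reacting carbons and stay unprotected.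
3. Decalin half: (−)-sclareol supplies all four ring stereocentres. Its side chain is cut to the methyl ketone and turned into the 2-alkyne (steps 1–2).
4. Monocyclic half: 4,4-dimethylcyclohexenone is iodinated and reduced (CBS) to set a carbinol centre. A Johnson–Claisen rearrangement transfers this centre to the ring CH next to the gem-dimethyl carbon, and allylsilane protodesilylation moves the alkene to the exocyclic position (steps 3–9).
5. The two halves are joined last, in step 10, by one-flask hydrozirconation, zinc transmetalation and palladium-catalysed alkylation, which also fixes the E geometry.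

Key step: step 10

Assumption: the hindered tertiary hydroxyl is carried free; under the basic or hydridic conditions of steps 2 and 10 it is taken to sit as its lithium or zirconium alkoxide and to be released on aqueous work-up.

**Step 1**
Reactants: 1 (−)-sclareol
Product: 3 4-[(1R,2R,4aS,8aS)-2-hydroxy-2,5,5,8a-tetramethyldecahydronaphthalen-1-yl]butan-2-one, via tetraol 2 (not isolated)
Conditions: OsO4 (2 mol%), NaIO4 (3.5 equiv), THF/H2O, 40 °C
Reagents that add atoms: none
Why: Lemieux–Johnson oxidative cleavage: the vinyl group, the only alkene, is dihydroxylated and periodate cleaves the resulting 13,14,15-triol array twice, so that C13 keeps its own oxygen as the ketone while the ring stereocentres are untouched.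

**Step 2**
Reactants: 3 4-[(1R,2R,4aS,8aS)-2-hydroxy-2,5,5,8a-tetramethyldecahydronaphthalen-1-yl]butan-2-one
Product: 6 (1R,2R,4aS,8aS)-2,5,5,8a-tetramethyl-1-(pent-3-yn-1-yl)decahydronaphthalen-2-ol, via enol phosphate 4 (not isolated), via lithium acetylide 5 (not isolated)
Conditions: 3 added to LDA (2.2 equiv), THF, −78 °C; ClP(O)(OEt)2, −78 °C to rt; LDA (2.5 equiv), −78 °C to rt; MeI, 0 °C to rt
Reagents that add atoms: iodomethane CI
Why: Methyl ketone to alkyne by the enol phosphate elimination route: kinetic deprotonation at the methyl group, O-phosphorylation of the enolate, LDA-induced elimination to the acetylide and C-methylation should follow in one flask, the hindered tertiary lithium alkoxide being too poor a nucleophile in THF to be phosphorylated or methylated.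

**Step 3**
Reactants: 7 4,4-dimethylcyclohex-2-en-1-one
Product: 8 2-iodo-4,4-dimethylcyclohex-2-en-1-one
Conditions: I2 (1.5 equiv), pyridine/CH2Cl2, rt
Reagents that add atoms: iodine II
Why: α-Iodination of an enone by conjugate addition of pyridine, iodination of the enolate and elimination, a standard route to 2-iodocycloalkenones.

**Step 4**
Reactants: 8 2-iodo-4,4-dimethylcyclohex-2-en-1-one
Product: 9 (1R)-2-iodo-4,4-dimethylcyclohex-2-en-1-ol
Conditions: (S)-2-methyl-CBS-oxazaborolidine (10 mol%), BH3·SMe2, THF, −20 °C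
Reagents that add atoms: none
Why: Corey–Bakshi–Shibata reduction: the α-iodoalkenyl arm acts as the large group and the ring CH2 as the small one, so the (S)-catalyst should deliver hydride to the face that gives the (1R)-carbinol, with the high selectivity typical of 2-halocycloalkenones (the enantiomeric purity can be raised by crystallisation of an ester derivative if needed).

**Step 5**
Reactants: 9 (1R)-2-iodo-4,4-dimethylcyclohex-2-en-1-ol
Product: 10 (1R)-4,4-dimethyl-2-[(trimethylsilyl)methyl]cyclohex-2-en-1-ol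
Conditions: Me3SiCH2MgCl (3 equiv), Pd(PPh3)4 (5 mol%), THF, 0 °C to rt
Reagents that add atoms: (trimethylsilyl)methylmagnesium chloride C[Si](C)(C)C[Mg]Cl
Why: Kumada coupling of a vinyl iodide with a Grignard reagent that has no β-hydrogen; the hydroxyl is carried as its magnesium alkoxide and the carbinol centre is not touched.

**Step 6**
Reactants: 10 (1R)-4,4-dimethyl-2-[(trimethylsilyl)methyl]cyclohex-2-en-1-ol
Product: 12 ethyl 2-[(1S)-6,6-dimethyl-2-[(trimethylsilyl)methyl]cyclohex-2-en-1-yl]acetate, via ketene acetal 11 (not isolated)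
Conditions: MeC(OEt)3 (6 equiv), EtCO2H (cat.), 140–170 °C, EtOH distilled off
Reagents that add atoms: triethyl orthoacetate CC(OCC)(OCC)OCC
Why: Johnson–Claisen rearrangement: the suprafacial [3,3] shift within the ring delivers the acetate carbon to the olefinic CH next to the gem-dimethyl carbon on the face from which the oxygen departs, so the (1R)-carbinol centre is transferred completely into the (S)-configured ring CH.

**Step 7**
Reactants: 12 ethyl 2-[(1S)-6,6-dimethyl-2-[(trimethylsilyl)methyl]cyclohex-2-en-1-yl]acetate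
Product: 13 ethyl 2-[(1S)-2,2-dimethyl-6-methylidenecyclohexyl]acetate
Conditions: CF3CO2H (1.1 equiv), CH2Cl2, −40 to −10 °C; Et3N quench
Reagents that add atoms: none
Why: SE2' protodesilylation of an allylsilane: protonation of the ring CH= gives a β-silyl cation that loses silicon at once, which places the double bond regiospecifically in the exocyclic position without involving the stereocentre.

**Step 8**
Reactants: 13 ethyl 2-[(1S)-2,2-dimethyl-6-methylidenecyclohexyl]acetate
Product: 14 2-[(1S)-2,2-dimethyl-6-methylidenecyclohexyl]ethan-1-ol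
Conditions: LiAlH4, Et2O, 0 °C
Reagents that add atoms: none
Why: Standard hydride reduction of an ester to the primary alcohol; the isolated 1,1-disubstituted alkene and the stereocentre are inert.

**Step 9**
Reactants: 14 2-[(1S)-2,2-dimethyl-6-methylidenecyclohexyl]ethan-1-ol
Product: 15 (2S)-2-(2-iodoethyl)-1,1-dimethyl-3-methylidenecyclohexane
Conditions: I2, PPh3, imidazole, CH2Cl2, 0 °C
Reagents that add atoms: iodine II
Why: Appel-type iodination of a primary alcohol by SN2 displacement of the oxyphosphonium ion under non-acidic conditions that leave the exocyclic alkene in place.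

**Step 10**
Reactants: 6 (1R,2R,4aS,8aS)-2,5,5,8a-tetramethyl-1-(pent-3-yn-1-yl)decahydronaphthalen-2-ol; 15 (2S)-2-(2-iodoethyl)-1,1-dimethyl-3-methylidenecyclohexane
Product: 18 (+)-ambrein, via alkenylzirconocene 16 (not isolated), via alkenylzinc chloride 17 (not isolated)
Conditions: 6, Cp2Zr(H)Cl (2.5 equiv), THF, 50 °C; ZnCl2 (1.5 equiv), 0 °C; then 15 (1.2 equiv), Pd2(dba)3 (2 mol%), P(c-C5H9)3 (8 mol%), N-methylimidazole, THF/NMP, 80 °C; aq NH4Cl
Reagents that add atoms: none
Why: Cp2Zr(H)Cl first turns the tertiary hydroxyl into a zirconium alkoxide and then adds H–Zr syn across the triple bond, and the excess hydride equilibrates the two regioisomers so that zirconium rests on C14, the alkyne carbon that carries only the small methyl group. Transmetalation to zinc and then to palladium goes with retention, oxidative addition of zerovalent palladium to the primary C–I bond of 15 is SN2-like, and the bulky electron-rich trialkylphosphine lets reductive elimination outrun β-hydride elimination. The closest known reaction types are the hydrozirconation–Negishi sequence of internal alkynes and the palladium/trialkylphosphine Negishi coupling of alkenylzinc halides with unactivated primary alkyl iodides. No ring is closed and no stereocentre is made, but the E geometry of the trisubstituted alkene follows from the syn addition (H on C13 cis to the metal on C14) and from retention in both transmetalations and in the reductive elimination. The step needs regioselectivity for C14 over C13, which the size difference between methyl and the 2-(decalinyl)ethyl group should secure under thermodynamic control; any minor regioisomer is removed by chromatography. It also needs chemoselectivity, secured because 15 with its 1,1-disubstituted alkene is added only after the hydride is consumed and because the hydroxyl is masked in the flask as its alkoxide.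

**Compound list**
1 | (−)-sclareol | C=C[C@](C)(O)CC[C@@H]1[C@@]2(C)CCCC(C)(C)[C@@H]2CC[C@@]1(C)O | starting material
2 | labdane-8,13,14,15-tetraol from dihydroxylation of 1 (C14 epimers) | OCC(O)[C@](C)(O)CC[C@@H]1[C@@]2(C)CCCC(C)(C)[C@@H]2CC[C@@]1(C)O | intermediate
3 | 4-[(1R,2R,4aS,8aS)-2-hydroxy-2,5,5,8a-tetramethyldecahydronaphthalen-1-yl]butan-2-one | CC(=O)CC[C@@H]1[C@@]2(C)CCCC(C)(C)[C@@H]2CC[C@@]1(C)O | intermediate
4 | lithium alkoxide of diethyl 4-[(1R,2R,4aS,8aS)-2-hydroxy-2,5,5,8a-tetramethyldecahydronaphthalen-1-yl]but-1-en-2-yl phosphate | C=C(CC[C@@H]1[C@@]2(C)CCCC(C)(C)[C@@H]2CC[C@@]1(C)[O-])OP(=O)(OCC)OCC.[Li+] | intermediate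
5 | dilithium salt (acetylide and alkoxide) of (1R,2R,4aS,8aS)-1-(but-3-yn-1-yl)-2,5,5,8a-tetramethyldecahydronaphthalen-2-ol | [Li+].[Li+].[C-]#CCC[C@@H]1[C@@]2(C)CCCC(C)(C)[C@@H]2CC[C@@]1(C)[O-] | intermediate
6 | (1R,2R,4aS,8aS)-2,5,5,8a-tetramethyl-1-(pent-3-yn-1-yl)decahydronaphthalen-2-ol | CC#CCC[C@@H]1[C@@]2(C)CCCC(C)(C)[C@@H]2CC[C@@]1(C)O | intermediate
7 | 4,4-dimethylcyclohex-2-en-1-one | O=C1C=CC(C)(C)CC1 | starting material
8 | 2-iodo-4,4-dimethylcyclohex-2-en-1-one | O=C1C(I)=CC(C)(C)CC1 | intermediate
9 | (1R)-2-iodo-4,4-dimethylcyclohex-2-en-1-ol | O[C@H]1C(I)=CC(C)(C)CC1 | intermediate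
10 | (1R)-4,4-dimethyl-2-[(trimethylsilyl)methyl]cyclohex-2-en-1-ol | O[C@H]1C(C[Si](C)(C)C)=CC(C)(C)CC1 | intermediate
11 | {[(6R)-6-(1-ethoxyethenyloxy)-3,3-dimethylcyclohex-1-en-1-yl]methyl}trimethylsilane | C=C(OCC)O[C@H]1C(C[Si](C)(C)C)=CC(C)(C)CC1 | intermediate
12 | ethyl 2-[(1S)-6,6-dimethyl-2-[(trimethylsilyl)methyl]cyclohex-2-en-1-yl]acetate | CCOC(=O)C[C@@H]1C(C[Si](C)(C)C)=CCCC1(C)C | intermediate
13 | ethyl 2-[(1S)-2,2-dimethyl-6-methylidenecyclohexyl]acetate | CCOC(=O)C[C@@H]1C(=C)CCCC1(C)C | intermediate
14 | 2-[(1S)-2,2-dimethyl-6-methylidenecyclohexyl]ethan-1-ol | OCC[C@@H]1C(=C)CCCC1(C)C | intermediate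
15 | (2S)-2-(2-iodoethyl)-1,1-dimethyl-3-methylidenecyclohexane | ICC[C@@H]1C(=C)CCCC1(C)C | intermediate
16 | (E)-alkenyl-Cp2ZrCl at C14 with the hydroxyl as its Cp2Zr(Cl) alkoxide (cyclopentadienyl rings drawn σ-bonded) | C/C(=C\CC[C@@H]1[C@@]2(C)CCCC(C)(C)[C@@H]2CC[C@@]1(C)O[Zr](Cl)(C1C=CC=C1)C1C=CC=C1)[Zr](Cl)(C1C=CC=C1)C1C=CC=C1 | intermediate
17 | (E)-alkenylzinc chloride at C14 with the hydroxyl as its Cp2Zr(Cl) alkoxide | Cl[Zn]/C(C)=C/CC[C@@H]1[C@@]2(C)CCCC(C)(C)[C@@H]2CC[C@@]1(C)O[Zr](Cl)(C1C=CC=C1)C1C=CC=C1 | intermediate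
18 | (+)-ambrein | C=C1CCCC(C)(C)[C@@H]1CC/C(C)=C/CC[C@@H]1[C@@]2(C)CCCC(C)(C)[C@@H]2CC[C@@]1(C)O | target

**Step count and risks**
Total steps: 10. Longest linear sequence: 8 (steps 3–9, then step 10).

Most likely to fail:

1. Step 10. The hindered α-methyl alkenyl group may transfer slowly to palladium, so that β-hydride elimination of the alkylpalladium species, protonolysis of the alkenylmetal or incomplete regio-equilibration takes over. The fallback reverses the polarity and sets out from 6 and 15. Hydrozirconation of 6 to 16 as before, followed by iodine, should give (1R,2R,4aS,8aS)-1-[(3E)-4-iodopent-3-en-1-yl]-2,5,5,8a-tetramethyldecahydronaphthalen-2-ol F1. Iodide 15 with t-BuLi (2 equiv, Et2O, −78 °C) should give 2-[(1S)-2,2-dimethyl-6-methylidenecyclohexyl]ethyllithium F2, which B-methoxy-9-BBN converts into the lithium B-alkyl-B-methoxy-9-BBN borinate F3. B-alkyl Suzuki–Miyaura coupling of F1 with F3 (Pd(dppf)Cl2, AsPh3, Cs2CO3, DMF/H2O, rt) comes back to the route at 18.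

2. Step 2. The tertiary alkoxide may add to the ketone (hemiketal) or be phosphorylated before the methyl group is enolised, and enolisation may not be fully regioselective. The fallback builds the alkyne from an aldehyde instead and sets out from 3. Haloform cleavage (NaOBr, dioxane/H2O) should give 3-[(1R,2R,4aS,8aS)-2-hydroxy-2,5,5,8a-tetramethyldecahydronaphthalen-1-yl]propanoic acid F4, which closes on acidification to ambreinolide F5 (the six-membered lactone). DIBAL-H (−78 °C) should give lactol F6, and Seyferth–Gilbert homologation with the Ohira–Bestmann reagent (K2CO3, MeOH) the terminal alkynol (1R,2R,4aS,8aS)-1-(but-3-yn-1-yl)-2,5,5,8a-tetramethyldecahydronaphthalen-2-ol F7. n-BuLi (2.1 equiv) then gives 5, and MeI comes back to the route at 6.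

3. Step 7. The acid may move the new exocyclic double bond into the ring, or the ester may lactonise onto the transient tertiary cation. The fallback avoids acid and silicon and sets out from 9. Johnson–Claisen rearrangement as in step 6 proceeds through [(1R)-2-iodo-4,4-dimethylcyclohex-2-en-1-yl] ketene acetal F8 to ethyl 2-[(1S)-2-iodo-6,6-dimethylcyclohex-2-en-1-yl]acetate F9. Stille coupling with Bu3SnCH2OH (Pd(PPh3)4, dioxane, 90 °C) should give ethyl 2-[(1S)-2-(hydroxymethyl)-6,6-dimethylcyclohex-2-en-1-yl]acetate F10. Mitsunobu displacement with 2-nitrobenzenesulfonylhydrazide (PPh3, DEAD, THF, −30 °C to rt) gives the N-alkyl-N-sulfonylhydrazine F11, which loses sulfinate to the allylic diazene F12. Its retro-ene loss of nitrogen delivers hydrogen to the ring carbon and comes back to the route at 13.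

**Further compounds**
F1 | step 10 | (1R,2R,4aS,8aS)-1-[(3E)-4-iodopent-3-en-1-yl]-2,5,5,8a-tetramethyldecahydronaphthalen-2-ol | C/C(I)=C\CC[C@@H]1[C@@]2(C)CCCC(C)(C)[C@@H]2CC[C@@]1(C)O
F2 | step 10 | 2-[(1S)-2,2-dimethyl-6-methylidenecyclohexyl]ethyllithium | [Li]CC[C@@H]1C(=C)CCCC1(C)C
F3 | step 10 | lithium B-{2-[(1S)-2,2-dimethyl-6-methylidenecyclohexyl]ethyl}-B-methoxy-9-borabicyclo[3.3.1]nonane borinate | [Li+].CO[B-]1(CC[C@@H]2C(=C)CCCC2(C)C)C2CCCC1CCC2
F4 | step 2 | 3-[(1R,2R,4aS,8aS)-2-hydroxy-2,5,5,8a-tetramethyldecahydronaphthalen-1-yl]propanoic acid | OC(=O)CC[C@@H]1[C@@]2(C)CCCC(C)(C)[C@@H]2CC[C@@]1(C)O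
F5 | step 2 | ambreinolide (six-membered lactone of F4) | O=C1CC[C@@H]2[C@@]3(C)CCCC(C)(C)[C@@H]3CC[C@@]2(C)O1
F6 | step 2 | lactol of ambreinolide (anomers) | OC1CC[C@@H]2[C@@]3(C)CCCC(C)(C)[C@@H]3CC[C@@]2(C)O1
F7 | step 2 | (1R,2R,4aS,8aS)-1-(but-3-yn-1-yl)-2,5,5,8a-tetramethyldecahydronaphthalen-2-ol | C#CCC[C@@H]1[C@@]2(C)CCCC(C)(C)[C@@H]2CC[C@@]1(C)O
F8 | step 7 | (6R)-6-(1-ethoxyethenyloxy)-1-iodo-3,3-dimethylcyclohex-1-ene | C=C(OCC)O[C@H]1C(I)=CC(C)(C)CC1
F9 | step 7 | ethyl 2-[(1S)-2-iodo-6,6-dimethylcyclohex-2-en-1-yl]acetate | CCOC(=O)C[C@@H]1C(I)=CCCC1(C)C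
F10 | step 7 | ethyl 2-[(1S)-2-(hydroxymethyl)-6,6-dimethylcyclohex-2-en-1-yl]acetate | CCOC(=O)C[C@@H]1C(CO)=CCCC1(C)C
F11 | step 7 | ethyl 2-[(1S)-2-{[1-(2-nitrobenzenesulfonyl)hydrazinyl]methyl}-6,6-dimethylcyclohex-2-en-1-yl]acetate | CCOC(=O)C[C@@H]1C(CN(N)S(=O)(=O)c2ccccc2[N+](=O)[O-])=CCCC1(C)C
F12 | step 7 | ethyl 2-[(1S)-2-(diazenylmethyl)-6,6-dimethylcyclohex-2-en-1-yl]acetate | CCOC(=O)C[C@@H]1C(CN=N)=CCCC1(C)C
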